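**Retrosynthetic overview**
1. Target 16 ⇐ hydrogenolysis of tetra-O-benzyl ether 15; both 4-methoxy groups are carried through from the start.
2. Flavone pyranone of 15 ⇐ cyclodehydration of β-diketone 14 ⇐ crossed Claisen condensation of the dilithium dianion 13 of acetophenone 12 with aroyl chloride 10; this C–C bond joins the two halves.
3. 10 ⇐ acid 9 ⇐ aldehyde 8 ⇐ Suzuki coupling of 8-iodoisoflavone 6 with boronic acid 7 (biaryl bond made early, on small fragments).
4. 6 ⇐ biochanin A 4 (benzylation, C-8 iodination) ⇐ deoxybenzoin 3 ⇐ phloroglucinol 1 + 4-methoxyphenylacetic acid 2.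
5. Ring order: isoflavone pyranone (step 2), then the biaryl (step 5), then the flavone pyranone (step 10).

Assumption: the target has no stereocentre and its SMILES assigns no configuration to the hindered biaryl axis, so the compound is made as drawn and no stereocontrol is needed.

**Route**

Step 1
Reactants: 1 phloroglucinol; 2 4-methoxyphenylacetic acid
Product: 3 2-(4-methoxyphenyl)-1-(2,4,6-trihydroxyphenyl)ethan-1-one
Conditions: BF3·OEt2 (promoter and solvent), 85 °C, 2 h; aq. NaOAc work-up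
Reagents that add atoms: none
Why: Friedel–Crafts (Houben–Hoesch-type) C-acylation of the very electron-rich phloroglucinol stops at the mono-ketone because the product is deactivated as its boron chelate.

Step 2
Reactants: 3 2-(4-methoxyphenyl)-1-(2,4,6-trihydroxyphenyl)ethan-1-one
Product: 4 biochanin A (5,7-dihydroxy-3-(4-methoxyphenyl)-4H-chromen-4-one)
Conditions: BF3·OEt2 (3 equiv), DMF, then MsCl (3 equiv), 70 °C, 2 h; aq. NaOAc work-up
Reagents that add atoms: N,N-dimethylformamide, CN(C)C=O (supplies C-2)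
Why: Vilsmeier-type formylation of the activated CH2 (a one-carbon Claisen-type condensation) and ring closure through one of the two equivalent ortho hydroxyls give the isoflavone, so only one regioisomer is possible.

Step 3
Reactants: 4 biochanin A
Product: 5 5,7-bis(benzyloxy)-3-(4-methoxyphenyl)-4H-chromen-4-one
Conditions: BnBr (3 equiv), K2CO3 (4 equiv), dry DMF, 80 °C, 12 h
Reagents that add atoms: benzyl bromide, BrCc1ccccc1
Why: Williamson etherification in which the 7-OH reacts fast and the chelated 5-OH is forced by heat and excess reagent, while anhydrous carbonate does not open the pyranone.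

Step 4
Reactants: 5 5,7-bis(benzyloxy)-3-(4-methoxyphenyl)-4H-chromen-4-one
Product: 6 5,7-bis(benzyloxy)-8-iodo-3-(4-methoxyphenyl)-4H-chromen-4-one
Conditions: NIS (1.05 equiv), CF3CO2H (10 mol%), MeCN/CH2Cl2, 0 °C to rt, dark
Reagents that add atoms: N-iodosuccinimide, O=C1CCC(=O)N1I
Why: Electrophilic aromatic iodination of the phloroglucinol-type ring A, where C-8 (between the ring oxygen and one OBn) is more accessible than C-6 (between two OBn), as found for 5,7-dialkoxyflavones; ring B is far less activated.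

Step 5
Reactants: 6 5,7-bis(benzyloxy)-8-iodo-3-(4-methoxyphenyl)-4H-chromen-4-one; 7 (5-formyl-2-methoxyphenyl)boronic acid (1.6 equiv)
Product: 8 3-[5,7-bis(benzyloxy)-3-(4-methoxyphenyl)-4-oxo-4H-chromen-8-yl]-4-methoxybenzaldehyde
Conditions: Pd(OAc)2 (5 mol%), 2-dicyclohexylphosphino-2',6'-dimethoxybiphenyl (SPhos, 10 mol%), K3PO4 (3 equiv), toluene/H2O 10:1, 80 °C
Reagents that add atoms: none
Why: Suzuki–Miyaura coupling in which the bulky, electron-rich biarylphosphine lets zerovalent palladium insert into the hindered C–I bond and form the tri-ortho-substituted biaryl, while the two-phase phosphate base spares the pyranone and the aldehyde.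

Step 6
Reactants: 8 3-[5,7-bis(benzyloxy)-3-(4-methoxyphenyl)-4-oxo-4H-chromen-8-yl]-4-methoxybenzaldehyde
Product: 9 3-[5,7-bis(benzyloxy)-3-(4-methoxyphenyl)-4-oxo-4H-chromen-8-yl]-4-methoxybenzoic acid
Conditions: NaClO2 (3 equiv), NaH2PO4 (3 equiv), 2-methyl-2-butene (20 equiv), t-BuOH/THF/H2O, 0 °C to rt
Reagents that add atoms: sodium chlorite, [Na+].[O-]Cl=O
Why: Pinnick oxidation is selective for the aldehyde in buffered, mildly acidic medium, and the alkene scavenger removes HOCl before it can chlorinate the electron-rich rings.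

Step 7
Reactants: 9 3-[5,7-bis(benzyloxy)-3-(4-methoxyphenyl)-4-oxo-4H-chromen-8-yl]-4-methoxybenzoic acid
Product: 10 3-[5,7-bis(benzyloxy)-3-(4-methoxyphenyl)-4-oxo-4H-chromen-8-yl]-4-methoxybenzoyl chloride (used crude)
Conditions: (COCl)2 (1.2 equiv), DMF (cat.), CH2Cl2, 0 °C to rt, 1 h; evaporate, strip with toluene
Reagents that add atoms: oxalyl chloride, O=C(Cl)C(=O)Cl
Why: Vilsmeier-catalysed acyl chloride formation is fast at the carboxylic acid, and a small excess at low temperature leaves the benzyl ethers and the pyranone carbonyl alone.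

Step 8
Reactants: 11 1-(2,4,6-trihydroxyphenyl)ethan-1-one (2',4',6'-trihydroxyacetophenone, dried)
Product: 12 1-[2,4-bis(benzyloxy)-6-hydroxyphenyl]ethan-1-one
Conditions: BnBr (2.05 equiv), K2CO3 (2.1 equiv), dry DMF, 0 °C to rt
Reagents that add atoms: benzyl bromide, BrCc1ccccc1
Why: Williamson etherification in which one ortho hydroxyl stays free because its hydrogen bond to the acetyl carbonyl makes it the least nucleophilic.

Step 9
Reactants: 12 1-[2,4-bis(benzyloxy)-6-hydroxyphenyl]ethan-1-one (1.2 equiv); 10 3-[5,7-bis(benzyloxy)-3-(4-methoxyphenyl)-4-oxo-4H-chromen-8-yl]-4-methoxybenzoyl chloride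
Product: 14 1-[2,4-bis(benzyloxy)-6-hydroxyphenyl]-3-{3-[5,7-bis(benzyloxy)-3-(4-methoxyphenyl)-4-oxo-4H-chromen-8-yl]-4-methoxyphenyl}propane-1,3-dione, via dilithium enolate-phenolate dianion 13 (not isolated)
Conditions: LiN(SiMe3)2 (3.5 equiv), THF, −78 to −10 °C, 1 h; recool to −78 °C, add 10 in THF, 1 h, then to 0 °C; cold aq. NH4Cl/1 M HCl
Reagents that add atoms: none
Why: Crossed Claisen condensation (enolate C-acylation) in which the acyl chloride is far more electrophilic at −78 °C than C-2 of the isoflavone, and the product is protected as its enolate by the third equivalent of base; any O-acylated ester rearranges to the same diketone under the basic conditions.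

Step 10
Reactants: 14 1-[2,4-bis(benzyloxy)-6-hydroxyphenyl]-3-{3-[5,7-bis(benzyloxy)-3-(4-methoxyphenyl)-4-oxo-4H-chromen-8-yl]-4-methoxyphenyl}propane-1,3-dione
Product: 15 5,7-bis(benzyloxy)-8-{5-[5,7-bis(benzyloxy)-4-oxo-4H-chromen-2-yl]-2-methoxyphenyl}-3-(4-methoxyphenyl)-4H-chromen-4-one
Conditions: p-toluenesulfonic acid monohydrate (0.2 equiv), toluene, 100 °C, Dean–Stark
Reagents that add atoms: none
Why: Acid-catalysed cyclodehydration (the ring-closing stage of a Baker–Venkataraman-type flavone synthesis) adds the free phenol to the far carbonyl and loses water, giving the flavone without an oxidation step; the isoflavone is stable to acid.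

Step 11
Reactants: 15 5,7-bis(benzyloxy)-8-{5-[5,7-bis(benzyloxy)-4-oxo-4H-chromen-2-yl]-2-methoxyphenyl}-3-(4-methoxyphenyl)-4H-chromen-4-one
Product: 16 5,7-dihydroxy-8-[5-(5,7-dihydroxy-4-oxo-4H-chromen-2-yl)-2-methoxyphenyl]-3-(4-methoxyphenyl)-4H-chromen-4-one (target)
Conditions: H2 (1 atm), Pd/C (10 wt% Pd), THF/MeOH 1:1, rt; stop at full conversion
Reagents that add atoms: none
Why: Catalytic hydrogenolysis cleaves the four benzyl ethers, while the aryl methyl ethers and both pyranone double bonds survive at 1 atm and room temperature if the reaction is stopped at completion.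

**Compound list**
1 | phloroglucinol (benzene-1,3,5-triol) | Oc1cc(O)cc(O)c1 | starting material
2 | 4-methoxyphenylacetic acid | COc1ccc(CC(=O)O)cc1 | starting material
3 | 2-(4-methoxyphenyl)-1-(2,4,6-trihydroxyphenyl)ethan-1-one | COc1ccc(CC(=O)c2c(O)cc(O)cc2O)cc1 | intermediate
4 | biochanin A, 5,7-dihydroxy-3-(4-methoxyphenyl)-4H-chromen-4-one | COc1ccc(-c2coc3cc(O)cc(O)c3c2=O)cc1 | intermediate
5 | 5,7-bis(benzyloxy)-3-(4-methoxyphenyl)-4H-chromen-4-one | COc1ccc(-c2coc3cc(OCc4ccccc4)cc(OCc4ccccc4)c3c2=O)cc1 | intermediate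
6 | 5,7-bis(benzyloxy)-8-iodo-3-(4-methoxyphenyl)-4H-chromen-4-one | COc1ccc(-c2coc3c(I)c(OCc4ccccc4)cc(OCc4ccccc4)c3c2=O)cc1 | intermediate
7 | (5-formyl-2-methoxyphenyl)boronic acid | COc1ccc(C=O)cc1B(O)O | starting material
8 | 3-[5,7-bis(benzyloxy)-3-(4-methoxyphenyl)-4-oxo-4H-chromen-8-yl]-4-methoxybenzaldehyde | COc1ccc(-c2coc3c(-c4cc(C=O)ccc4OC)c(OCc4ccccc4)cc(OCc4ccccc4)c3c2=O)cc1 | intermediate
9 | 3-[5,7-bis(benzyloxy)-3-(4-methoxyphenyl)-4-oxo-4H-chromen-8-yl]-4-methoxybenzoic acid | COc1ccc(-c2coc3c(-c4cc(C(=O)O)ccc4OC)c(OCc4ccccc4)cc(OCc4ccccc4)c3c2=O)cc1 | intermediate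
10 | 3-[5,7-bis(benzyloxy)-3-(4-methoxyphenyl)-4-oxo-4H-chromen-8-yl]-4-methoxybenzoyl chloride | COc1ccc(-c2coc3c(-c4cc(C(=O)Cl)ccc4OC)c(OCc4ccccc4)cc(OCc4ccccc4)c3c2=O)cc1 | intermediate
11 | 1-(2,4,6-trihydroxyphenyl)ethan-1-one | CC(=O)c1c(O)cc(O)cc1O | starting material
12 | 1-[2,4-bis(benzyloxy)-6-hydroxyphenyl]ethan-1-one | CC(=O)c1c(O)cc(OCc2ccccc2)cc1OCc1ccccc1 | intermediate
13 | dilithium 3,5-bis(benzyloxy)-2-(1-oxidoethenyl)phenolate (dianion of 12, not isolated) | [Li+].[Li+].C=C([O-])c1c([O-])cc(OCc2ccccc2)cc1OCc1ccccc1 | intermediate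
14 | 1-[2,4-bis(benzyloxy)-6-hydroxyphenyl]-3-{3-[5,7-bis(benzyloxy)-3-(4-methoxyphenyl)-4-oxo-4H-chromen-8-yl]-4-methoxyphenyl}propane-1,3-dione | COc1ccc(-c2coc3c(-c4cc(C(=O)CC(=O)c5c(O)cc(OCc6ccccc6)cc5OCc5ccccc5)ccc4OC)c(OCc4ccccc4)cc(OCc4ccccc4)c3c2=O)cc1 | intermediate
15 | 5,7-bis(benzyloxy)-8-{5-[5,7-bis(benzyloxy)-4-oxo-4H-chromen-2-yl]-2-methoxyphenyl}-3-(4-methoxyphenyl)-4H-chromen-4-one | COc1ccc(-c2coc3c(-c4cc(-c5cc(=O)c6c(OCc7ccccc7)cc(OCc7ccccc7)cc6o5)ccc4OC)c(OCc4ccccc4)cc(OCc4ccccc4)c3c2=O)cc1 | intermediate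
16 | 5,7-dihydroxy-8-[5-(5,7-dihydroxy-4-oxo-4H-chromen-2-yl)-2-methoxyphenyl]-3-(4-methoxyphenyl)-4H-chromen-4-one (no stereocentre) | COc1ccc(-c2coc3c(-c4cc(-c5cc(=O)c6c(O)cc(O)cc6o5)ccc4OC)c(O)cc(O)c3c2=O)cc1 | target

**Totals and risks**
Total step count: 11. Longest linear sequence: 10 steps (steps 1 to 7 and 9 to 11, from phloroglucinol); the acetophenone branch is step 8.

The three steps most likely to fail:

Step 4, site of iodination. If iodination of 5 gives the C-6 isomer or attacks ring B, the halogen is placed before the pyranone is closed. This fallback sets out from compound 3. Selective benzylation (BnBr 2 equiv, K2CO3, DMF, rt) leaves only the chelated hydroxyl free and gives 1-[2,4-bis(benzyloxy)-6-hydroxyphenyl]-2-(4-methoxyphenyl)ethan-1-one F1. Iodination ortho to that single free phenol (NIS, or benzyltrimethylammonium dichloroiodate with NaHCO3, CH2Cl2/MeOH) gives 1-[4,6-bis(benzyloxy)-2-hydroxy-3-iodophenyl]-2-(4-methoxyphenyl)ethan-1-one F2. Ring closure with N,N-dimethylformamide dimethyl acetal (toluene, 90 °C) can only use the hydroxyl next to the iodinated carbon, so the iodine ends at C-8. The fallback comes back to the route at compound 6.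

Step 5, hindered Suzuki coupling. If boronic acid 7 protodeboronates faster than it couples, the polarity of the coupling is reversed. This fallback sets out from compound 6. Miyaura borylation (bis(pinacolato)diboron, PdCl2(dppf), KOAc, 1,4-dioxane, 90 °C) gives 5,7-bis(benzyloxy)-3-(4-methoxyphenyl)-8-(4,4,5,5-tetramethyl-1,3,2-dioxaborolan-2-yl)-4H-chromen-4-one F3. This is coupled with commercial 3-bromo-4-methoxybenzaldehyde (Pd(OAc)2, SPhos, K3PO4, toluene/H2O, 80 °C), an unhindered and stable electrophile. The fallback comes back to the route at compound 8.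

Step 9, Claisen condensation beside a base-sensitive isoflavone. If the enolate or the amide base attacks C-2 of the isoflavone, the flavone is built by an aldol route that uses no strong base. This fallback sets out from compound 8 together with acetophenone 12. A BF3·OEt2-mediated Claisen–Schmidt aldol condensation in 1,4-dioxane at rt gives (E)-1-[2,4-bis(benzyloxy)-6-hydroxyphenyl]-3-{3-[5,7-bis(benzyloxy)-3-(4-methoxyphenyl)-4-oxo-4H-chromen-8-yl]-4-methoxyphenyl}prop-2-en-1-one F4. Oxidative cyclisation with I2 (10 mol%) in DMSO at 120 °C closes and dehydrogenates the chalcone. The fallback comes back to the route at compound 15.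

**Further compounds**
F1 | step 4 | 1-[2,4-bis(benzyloxy)-6-hydroxyphenyl]-2-(4-methoxyphenyl)ethan-1-one | COc1ccc(CC(=O)c2c(O)cc(OCc3ccccc3)cc2OCc2ccccc2)cc1
F2 | step 4 | 1-[4,6-bis(benzyloxy)-2-hydroxy-3-iodophenyl]-2-(4-methoxyphenyl)ethan-1-one | COc1ccc(CC(=O)c2c(O)c(I)c(OCc3ccccc3)cc2OCc2ccccc2)cc1
F3 | step 5 | 5,7-bis(benzyloxy)-3-(4-methoxyphenyl)-8-(4,4,5,5-tetramethyl-1,3,2-dioxaborolan-2-yl)-4H-chromen-4-one | COc1ccc(-c2coc3c(B4OC(C)(C)C(C)(C)O4)c(OCc4ccccc4)cc(OCc4ccccc4)c3c2=O)cc1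
F4 | step 9 | (E)-1-[2,4-bis(benzyloxy)-6-hydroxyphenyl]-3-{3-[5,7-bis(benzyloxy)-3-(4-methoxyphenyl)-4-oxo-4H-chromen-8-yl]-4-methoxyphenyl}prop-2-en-1-one | COc1ccc(-c2coc3c(-c4cc(/C=C/C(=O)c5c(O)cc(OCc6ccccc6)cc5OCc5ccccc5)ccc4OC)c(OCc4ccccc4)cc(OCc4ccccc4)c3c2=O)cc1
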